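**Plan**

- Retrosynthesis: the O6–C1′ geranyl ether is cut first. Then the whole benzene ring is removed by cutting C4a–C5 and C8–C8a. The lactone half (C1, O2, C3, C4, C4a, C8a with 3-Me and 4-OAc) becomes a 3-bromo-5,6-dihydropyran-2-one; C5–C8 with O5, O6 and O8 become the bis(silyl) dienol ether of methyl 4-methoxyacetoacetate.
- Forward: the δ-lactone ring comes first (oxidative Ferrier rearrangement of 3,4-di-O-acetyl-L-fucal, then α-bromination). The benzene ring is then built on the lactone C=C in one flask by [4+2] annulation and aromatisation. The geranyl chain is joined last at the only non-chelated phenol.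
- Stereochemistry: C3 (S), C4 (S), their cis relation and the acetate itself are C5, C4 and the 4-O-acetyl group of L-fucal. No stereocentre is created in the route; both are only carried.
- Enabling feature: the arene shares only the C4a–C8a bond with the lactone ring, and C8a is α and C4a is β to the lactone carbonyl C1. The other four arene carbons carry OMe (C5), O (C6), H (C7) and O (C8), which is the pattern of a 4-methoxyacetoacetate. The nucleophilic diene terminus (future C5) is therefore matched with electrophilic C4a, and the ketene-acetal carbon (future C8) with C8a. This places the free 8-OH next to the carbonyl and leaves 6-OH as the only unchelated phenol.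

Key step: step 5

Remark on the chemistry: 1, 6 and 12 are taken as purchased. Enol ether 7 and diene 8 are used as mixtures of double-bond isomers. The anomeric carbon of 2, C3/C4 of 4, and the ring carbons made and destroyed again within step 5 (in 9 and 10) are of no consequence. The SMILES carry no descriptors at these positions.

**Step 1**
Reactants: 1 3,4-di-O-acetyl-L-fucal
Product: 3 (5S,6S)-6-methyl-2-oxo-5,6-dihydro-2H-pyran-5-yl acetate, via anomeric perester 2 (not isolated)
Conditions: mCPBA (1.3 equiv, dried), BF3·OEt2 (0.2 equiv), CH2Cl2, −20 → 0 °C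
Reagents that add atoms: 3-chloroperbenzoic acid (mCPBA), OOC(=O)c1cccc(Cl)c1
Why: Oxidative Ferrier rearrangement: BF3 ionises the allylic 3-acetate, the peracid traps the allyl oxocarbenium ion at C1, and the perester fragments (Kornblum–DeLaMare type) to the enone lactone, while sugar C4 and C5 are untouched and become C5 and C6 of 3.

**Step 2**
Reactants: 3 (5S,6S)-6-methyl-2-oxo-5,6-dihydro-2H-pyran-5-yl acetate
Product: 5 (5S,6S)-3-bromo-6-methyl-2-oxo-5,6-dihydro-2H-pyran-5-yl acetate, via 3,4-dibromolactone 4 (not isolated)
Conditions: Br2 (1.05 equiv), CH2Cl2, 0 → 23 °C; then Et3N (1.1 equiv), 0 °C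
Reagents that add atoms: bromine, BrBr
Why: Bromine addition to the enoate followed by E1cB loss of HBr (the α-hydrogen is the only acidic one and the β-bromide leaves) is the standard bromination–dehydrobromination route to 3-bromo-5,6-dihydropyran-2-ones, and the cold, near-stoichiometric base should leave C5 and C6 unchanged.

**Step 3**
Reactants: 6 methyl 4-methoxyacetoacetate
Product: 7 methyl 4-methoxy-3-(trimethylsilyloxy)but-2-enoate
Conditions: TMSCl (1.3 equiv), Et3N (1.5 equiv), hexane, 23 °C
Reagents that add atoms: chlorotrimethylsilane, C[Si](C)(C)Cl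
Why: O-Silylation of the enol of a β-keto ester under amine base is the usual first stage in making 1,3-bis(silyloxy)dienes.

**Step 4**
Reactants: 7 methyl 4-methoxy-3-(trimethylsilyloxy)but-2-enoate
Product: 8 1,4-dimethoxy-1,3-bis(trimethylsilyloxy)buta-1,3-diene
Conditions: LDA (1.1 equiv, commercial solution), THF, −78 °C; then TMSCl (1.2 equiv), −78 → 0 °C; used crude
Reagents that add atoms: chlorotrimethylsilane, C[Si](C)(C)Cl
Why: γ-Deprotonation of the silyloxy enoate at the CH2OMe group gives the extended ester enolate, which is O-silylated to the ketene-acetal diene (silyl dienol ether formation).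

**Step 5**
Reactants: 5 (5S,6S)-3-bromo-6-methyl-2-oxo-5,6-dihydro-2H-pyran-5-yl acetate; 8 1,4-dimethoxy-1,3-bis(trimethylsilyloxy)buta-1,3-diene (2.5 equiv)
Product: 11 (3S,4S)-6,8-dihydroxy-5-methoxy-3-methyl-1-oxoisochroman-4-yl acetate, via silyl cycloadduct 9 (not isolated), via bromo triketone 10 (not isolated)
Conditions: PhMe, 100 °C (sealed tube); then 1 M aq HCl–THF, 0 → 23 °C
Reagents that add atoms: none
Why: Proposed new method: the electron-rich terminus C4 of 8 (pushed by the two ketene-acetal oxygens on C1 and the silyloxy group on C3) bonds to the β-carbon C4 of bromo-enoate 5 and C1 of 8 bonds to the bromine-bearing α-carbon, either as an asynchronous Diels–Alder reaction or as a Mukaiyama–Michael addition followed by Claisen-type closure, both of which give carbocycle 9; the closest known reaction type is the benzannulation of 1,1,3-trioxygenated silyloxy dienes with haloquinones and α-halo enones used as alkyne equivalents, which has not been shown for an α-bromo-α,β-unsaturated δ-lactone. The one ring closed is the six-membered carbocycle C4a–C5–C6–C7–C8–C8a, formed by intermolecular [4+2] annulation onto the C3=C4 bond of the lactone. Aqueous acid then removes both silyl groups and collapses the C8 mixed ketal to a ketone with loss of methanol, giving 10, which is at the oxidation level of an arene hydrobromide: enolisation of the C6 and C8 carbonyls lets bromide leave from C8a as a 5-methoxy-stabilised arenium ion that loses H-4a, so the 6,8-dihydroxy arene forms with O8 next to the lactone carbonyl. No lasting stereocentre is created (C4a, C5, C8 and C8a all end sp2), so facial and endo/exo selectivity are irrelevant, and C3 and C4 of 11 are carried from 5 because neither is acidic nor on a reacting carbon. The selectivities needed are the regiochemistry (5-OMe next to C4a, 8-OH next to C8a), secured by the matched polarisation of the two partners, and loss of HBr rather than methanol, secured because in the bis-enol that releases bromide C5 is already sp2 and its methoxy group can no longer leave.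

**Step 6**
Reactants: 11 (3S,4S)-6,8-dihydroxy-5-methoxy-3-methyl-1-oxoisochroman-4-yl acetate; 12 geranyl bromide (1.05 equiv)
Product: 13 (3S,4S)-6-[(2E)-3,7-dimethylocta-2,6-dienyloxy]-8-hydroxy-5-methoxy-3-methyl-1-oxoisochroman-4-yl acetate
Conditions: K2CO3 (1.2 equiv), acetone, 23 °C
Reagents that add atoms: none
Why: Williamson etherification in which the 8-OH is held in a hydrogen bond to the lactone carbonyl, so the free and more acidic 6-OH should be alkylated selectively by SN2 at the primary allylic bromide (E geometry kept), under conditions mild enough for the acetate and both stereocentres.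

**Compound list**

1 | 3,4-di-O-acetyl-L-fucal, (2S,3R,4S)-2-methyl-3,4-dihydro-2H-pyran-3,4-diyl diacetate | C1=C[C@H](OC(C)=O)[C@H](OC(C)=O)[C@H](C)O1 | starting material
2 | 4-O-acetyl-2,3,6-trideoxy-L-threo-hex-2-enopyranosyl 3-chloroperbenzoate (anomeric perester, anomers) | Clc1cccc(c1)C(=O)OOC2C=C[C@H](OC(C)=O)[C@H](C)O2 | intermediate (not isolated)
3 | (5S,6S)-6-methyl-2-oxo-5,6-dihydro-2H-pyran-5-yl acetate (4-O-acetyl-2,3,6-trideoxy-L-threo-hex-2-enono-1,5-lactone) | O=C1C=C[C@H](OC(C)=O)[C@H](C)O1 | intermediate
4 | trans-3,4-dibromide of 3: 3,4-dibromo-6-methyl-2-oxotetrahydro-2H-pyran-5-yl acetate, acetoxy- and methyl-bearing carbons as in 3 | O=C1C(Br)C(Br)[C@H](OC(C)=O)[C@H](C)O1 | intermediate (not isolated)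
5 | (5S,6S)-3-bromo-6-methyl-2-oxo-5,6-dihydro-2H-pyran-5-yl acetate | O=C1C(Br)=C[C@H](OC(C)=O)[C@H](C)O1 | intermediate
6 | methyl 4-methoxyacetoacetate (methyl 4-methoxy-3-oxobutanoate) | COCC(=O)CC(=O)OC | starting material
7 | methyl 4-methoxy-3-(trimethylsilyloxy)but-2-enoate | COCC(O[Si](C)(C)C)=CC(=O)OC | intermediate
8 | 1,4-dimethoxy-1,3-bis(trimethylsilyloxy)buta-1,3-diene | COC=C(O[Si](C)(C)C)C=C(OC)O[Si](C)(C)C | intermediate
9 | (3S,4S)-8a-bromo-5,8-dimethoxy-3-methyl-1-oxo-6,8-bis(trimethylsilyloxy)-3,4,4a,5,8,8a-hexahydro-1H-isochromen-4-yl acetate (silyl cycloadduct) | COC1C(O[Si](C)(C)C)=CC(OC)(O[Si](C)(C)C)C2(Br)C1[C@H](OC(C)=O)[C@H](C)OC2=O | intermediate (not isolated)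
10 | (3S,4S)-8a-bromo-5-methoxy-3-methyl-1,6,8-trioxooctahydro-1H-isochromen-4-yl acetate (bromo triketone) | COC1C(=O)CC(=O)C2(Br)C1[C@H](OC(C)=O)[C@H](C)OC2=O | intermediate (not isolated)
11 | (3S,4S)-6,8-dihydroxy-5-methoxy-3-methyl-1-oxoisochroman-4-yl acetate | COc1c(O)cc(O)c2c1[C@H](OC(C)=O)[C@H](C)OC2=O | intermediate
12 | geranyl bromide, (2E)-1-bromo-3,7-dimethylocta-2,6-diene | BrC/C=C(\C)CCC=C(C)C | starting material
13 | (3S,4S)-6-[(2E)-3,7-dimethylocta-2,6-dienyloxy]-8-hydroxy-5-methoxy-3-methyl-1-oxoisochroman-4-yl acetate | COc1c(OC/C=C(\C)CCC=C(C)C)cc(O)c2c1[C@H](OC(C)=O)[C@H](C)OC2=O | target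

**Count and risks**

Total step count: 6. Longest linear sequence: 4 steps (1 → 3 → 5 → 11 → 13; the diene branch 6 → 7 → 8 → 11 → 13 is equally long).

Steps most likely to fail:

1. Step 5 (Proposed new method). The bromo lactone may be too weak a dienophile, so that thermal decay of the diene outruns the annulation. The adduct may also fail to shed HBr cleanly and instead stall or lose acetic acid. The fallback sets out from 5 and comes back at 11.
   - Thiophenol and Et3N in CH2Cl2 (conjugate addition, episulfonium formation and loss of HBr, a known route from α-bromo enones to α-arylthio enones) should give (5S,6S)-6-methyl-2-oxo-3-(phenylthio)-5,6-dihydro-2H-pyran-5-yl acetate F1.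
   - mCPBA (1.0 equiv, CH2Cl2, −78 °C) should oxidise F1 at sulfur to (5S,6S)-6-methyl-2-oxo-3-(phenylsulfinyl)-5,6-dihydro-2H-pyran-5-yl acetate F2; either sulfur epimer serves.
   - The sulfinyl group is a known, much stronger activator of unsaturated lactones toward silyloxy dienes. With 8 in PhMe (0 → 60 °C) it should give the sulfinyl cycloadduct F3.
   - F3 should lose benzenesulfenic acid by thermal syn-elimination with the cis H-4a, giving the silylated cyclohexadiene F4. The same acidic work-up should convert F4 into 11.

2. Step 2. The neighbouring acetate may take part in the bromination (acetoxonium ion, acetyl shift, loss of the C5 configuration). The addition to the electron-poor alkene may be slow, or Et3N may epimerise C5 by γ-deprotonation. The fallback sets out from 3 and comes back at 11.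
   - Iodine and pyridine in CH2Cl2 at 23 °C (amine conjugate addition, α-iodination of the enolate, loss of the amine; no cation next to the acetate) should give (5S,6S)-3-iodo-6-methyl-2-oxo-5,6-dihydro-2H-pyran-5-yl acetate F5.
   - F5 would be used in place of 5 under the conditions of step 5. This should give the iodo cycloadduct F6, then the iodo triketone F7, which should lose HI to give 11.

3. Step 6. The phenoxide may be alkylated twice (also at 8-OH) or at carbon C7 between the two oxygens, or the base may remove the acetate. The fallback sets out from 11 and comes back at 13.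
   - Mitsunobu coupling of 11 with geraniol (PPh3, DIAD, THF, 0 °C) activates the alcohol instead of the phenol. It selects the more acidic, non-chelated 6-OH under neutral conditions.
   - No compound outside the list is formed (F0).

**Further compounds**

F1 | step 5 | (5S,6S)-6-methyl-2-oxo-3-(phenylthio)-5,6-dihydro-2H-pyran-5-yl acetate | O=C1C(Sc2ccccc2)=C[C@H](OC(C)=O)[C@H](C)O1
F2 | step 5 | (5S,6S)-6-methyl-2-oxo-3-(phenylsulfinyl)-5,6-dihydro-2H-pyran-5-yl acetate | O=C1C(S(=O)c2ccccc2)=C[C@H](OC(C)=O)[C@H](C)O1
F3 | step 5 | (3S,4S)-5,8-dimethoxy-3-methyl-1-oxo-8a-(phenylsulfinyl)-6,8-bis(trimethylsilyloxy)-3,4,4a,5,8,8a-hexahydro-1H-isochromen-4-yl acetate | COC1C(O[Si](C)(C)C)=CC(OC)(O[Si](C)(C)C)C2(S(=O)c3ccccc3)C1[C@H](OC(C)=O)[C@H](C)OC2=O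
F4 | step 5 | (3S,4S)-5,8-dimethoxy-3-methyl-1-oxo-6,8-bis(trimethylsilyloxy)-3,4,5,8-tetrahydro-1H-isochromen-4-yl acetate | COC1C(O[Si](C)(C)C)=CC(OC)(O[Si](C)(C)C)C2=C1[C@H](OC(C)=O)[C@H](C)OC2=O
F5 | step 2 | (5S,6S)-3-iodo-6-methyl-2-oxo-5,6-dihydro-2H-pyran-5-yl acetate | O=C1C(I)=C[C@H](OC(C)=O)[C@H](C)O1
F6 | step 2 | (3S,4S)-8a-iodo-5,8-dimethoxy-3-methyl-1-oxo-6,8-bis(trimethylsilyloxy)-3,4,4a,5,8,8a-hexahydro-1H-isochromen-4-yl acetate | COC1C(O[Si](C)(C)C)=CC(OC)(O[Si](C)(C)C)C2(I)C1[C@H](OC(C)=O)[C@H](C)OC2=O
F7 | step 2 | (3S,4S)-8a-iodo-5-methoxy-3-methyl-1,6,8-trioxooctahydro-1H-isochromen-4-yl acetate | COC1C(=O)CC(=O)C2(I)C1[C@H](OC(C)=O)[C@H](C)OC2=O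
F0 | step 6 | none | none
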